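**Retrosynthetic overview**
- The free 5-OH is unmasked last from its acetate by a carboxylesterase at pH 7, because base would racemise C2 through retro-oxa-Michael ring opening.
- The C2–aryl bond and the only stereocentre come from a Rh-catalysed asymmetric 1,4-addition of 3,4-dimethoxyphenylboronic acid to a 5-acetoxy-6,7-dimethoxychromone.
- The acetoxychromone comes from 5,6,7-trimethoxychromone by chelation-controlled cleavage of the peri 5-OMe, then acetylation.
- The chromone comes from commercial 6'-hydroxy-2',3',4'-trimethoxyacetophenone and DMF-DMA (enaminone, then acid ring closure).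
- Ring order: the A ring is bought, the pyranone ring is closed on it, and the B ring is attached last as an intact aryl group.

Assumption: the target SMILES is read as (2S)-5-hydroxy-6,7,3',4'-tetramethoxyflavanone; compounds 1, 2, 6 and 8, the Rh precursor, the ligand and the enzyme are taken as catalogue items.

**Route**

Step 1
Reactants: 1 1-(6-hydroxy-2,3,4-trimethoxyphenyl)ethan-1-one; 2 N,N-dimethylformamide dimethyl acetal
Product: 3 (E)-3-(dimethylamino)-1-(6-hydroxy-2,3,4-trimethoxyphenyl)prop-2-en-1-one
Conditions: DMF-DMA (2 equiv), toluene, 100 °C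
Reagents that add atoms: N,N-dimethylformamide dimethyl acetal, COC(OC)N(C)C
Why: Amide-acetal condensation at the acetyl CH3 gives the stable E vinylogous amide (enaminone), and the hydrogen-bonded phenol is not methylated.

Step 2
Reactants: 3 (E)-3-(dimethylamino)-1-(6-hydroxy-2,3,4-trimethoxyphenyl)prop-2-en-1-one
Product: 4 5,6,7-trimethoxy-4H-chromen-4-one
Conditions: conc. HCl, CH2Cl2, 40 °C
Reagents that add atoms: none
Why: Acid-promoted intramolecular oxa-Michael addition–elimination (loss of dimethylamine) closes the pyranone ring, and only one phenol is free so the regiochemistry is fixed.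

Step 3
Reactants: 4 5,6,7-trimethoxy-4H-chromen-4-one
Product: 5 5-hydroxy-6,7-dimethoxy-4H-chromen-4-one
Conditions: BCl3 (1.2 equiv), CH2Cl2, −78 → 0 °C; then H2O
Reagents that add atoms: none
Why: Chelation-controlled Lewis-acid ether cleavage, in which BCl3 bound to the C4 carbonyl cleaves only the peri 5-OMe through a six-membered boron chelate.

Step 4
Reactants: 5 5-hydroxy-6,7-dimethoxy-4H-chromen-4-one; 6 acetic anhydride
Product: 7 6,7-dimethoxy-4-oxo-4H-chromen-5-yl acetate
Conditions: Ac2O, pyridine, DMAP (cat.), 25 → 50 °C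
Reagents that add atoms: acetic anhydride, CC(=O)OC(C)=O
Why: DMAP-catalysed O-acylation masks the acac-like 5-OH/4-C=O unit, which would otherwise chelate Rh(I), and makes the enone a better acceptor.

Step 5
Reactants: 7 6,7-dimethoxy-4-oxo-4H-chromen-5-yl acetate; 8 3,4-dimethoxyphenylboronic acid
Product: 9 (2S)-2-(3,4-dimethoxyphenyl)-6,7-dimethoxy-4-oxo-3,4-dihydro-2H-chromen-5-yl acetate
Conditions: [Rh(OH)(cod)]2 (1.5 mol%), (S)-MeO-F12-BIPHEP (3.3 mol%), 8 (2.5 equiv), toluene/H2O 10:1, 25–40 °C, no added base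
Reagents that add atoms: 3,4-dimethoxyphenylboronic acid, COc1ccc(B(O)O)cc1OC
Why: Hayashi–Miyaura Rh(I)-catalysed asymmetric 1,4-addition, in which the aryl–Rh species with the (S)-biaryl bisphosphine adds to the Re face of C2 (same facial sense as (S)-BINAP with cyclohexenone) to set 2S, and water protonates the Rh enolate.

Step 6
Reactants: 9 (2S)-2-(3,4-dimethoxyphenyl)-6,7-dimethoxy-4-oxo-3,4-dihydro-2H-chromen-5-yl acetate
Product: 10 (2S)-2-(3,4-dimethoxyphenyl)-5-hydroxy-6,7-dimethoxy-2,3-dihydro-4H-chromen-4-one (target)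
Conditions: carboxylesterase (pig liver esterase), phosphate buffer (0.2 M, pH 7.0)/DMSO 9:1, 30 °C
Reagents that add atoms: none
Why: Enzymatic ester hydrolysis by a serine-hydrolase carboxylesterase removes the aryl acetate at neutral pH, where neither E1cB ring opening nor enolisation can racemise C2, and the methyl ethers and ketone are untouched.

**Compound list**
1 | 1-(6-hydroxy-2,3,4-trimethoxyphenyl)ethan-1-one | CC(=O)c1c(O)cc(OC)c(OC)c1OC | starting material
2 | N,N-dimethylformamide dimethyl acetal | COC(OC)N(C)C | starting material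
3 | (E)-3-(dimethylamino)-1-(6-hydroxy-2,3,4-trimethoxyphenyl)prop-2-en-1-one | CN(C)/C=C/C(=O)c1c(O)cc(OC)c(OC)c1OC | intermediate
4 | 5,6,7-trimethoxy-4H-chromen-4-one | COc1cc2occc(=O)c2c(OC)c1OC | intermediate
5 | 5-hydroxy-6,7-dimethoxy-4H-chromen-4-one | COc1cc2occc(=O)c2c(O)c1OC | intermediate
6 | acetic anhydride | CC(=O)OC(C)=O | starting material
7 | 6,7-dimethoxy-4-oxo-4H-chromen-5-yl acetate | COc1cc2occc(=O)c2c(OC(C)=O)c1OC | intermediate
8 | 3,4-dimethoxyphenylboronic acid | COc1ccc(B(O)O)cc1OC | starting material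
9 | (2S)-2-(3,4-dimethoxyphenyl)-6,7-dimethoxy-4-oxo-3,4-dihydro-2H-chromen-5-yl acetate | COc1ccc([C@@H]2CC(=O)c3c(cc(OC)c(OC)c3OC(C)=O)O2)cc1OC | intermediate
10 | (2S)-2-(3,4-dimethoxyphenyl)-5-hydroxy-6,7-dimethoxy-2,3-dihydro-4H-chromen-4-one | COc1ccc([C@@H]2CC(=O)c3c(cc(OC)c(OC)c3O)O2)cc1OC | target

**Step count and risks**

Total steps: 6. Longest linear sequence: 6 (1 → 10).

The three steps most likely to fail:

Step 5 (asymmetric 1,4-addition). The trioxygenated chromone is an electron-rich acceptor, 8 can protodeboronate, and any acetate loss would give a phenol that chelates Rh. The 2S sense rests on the cyclohexenone facial model and should be confirmed on 9 by chiral HPLC and CD. The fallback sets out from 7 and comes back at 9, and sets C2 by asymmetric hydrogenation instead of asymmetric arylation. Pd(II)-catalysed oxidative arylation of 7 with 8 (Pd(TFA)2, DMSO, DDQ as terminal oxidant; conjugate addition then dehydrogenation) gives the flavone 2-(3,4-dimethoxyphenyl)-6,7-dimethoxy-4-oxo-4H-chromen-5-yl acetate F1. Base-free hydrogenation with a chiral Ru–bis(NHC) catalyst (antipode chosen for 2S) reduces C2=C3 enantioselectively. The over-reduced portion is the cis-flavan-4-ol (2S,4S)-2-(3,4-dimethoxyphenyl)-4-hydroxy-6,7-dimethoxy-3,4-dihydro-2H-chromen-5-yl acetate F2, whose C4 configuration is immaterial. Dess–Martin periodinane oxidises F2 at C4 so that all material converges on 9.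

Step 6 (enzymatic deacetylation). The acetate sits between the 6-OMe and the peri carbonyl, a position that lipases and esterases can turn over slowly. The fallback sets out from 5 and comes back at 10, and moves the scissile ester away from the hindered position. Alkylation of 5 with chloromethyl pivalate (ClCOC(=O)C(C)(C)C; K2CO3, NaI, DMF, 50 °C) gives [(6,7-dimethoxy-4-oxo-4H-chromen-5-yl)oxy]methyl 2,2-dimethylpropanoate F3. The Rh-catalysed addition of 8 under the step 5 conditions gives {[(2S)-2-(3,4-dimethoxyphenyl)-6,7-dimethoxy-4-oxo-3,4-dihydro-2H-chromen-5-yl]oxy}methyl 2,2-dimethylpropanoate F4. The same carboxylesterase hydrolyses the remote pivalate to the hydroxymethyl ether (2S)-2-(3,4-dimethoxyphenyl)-5-(hydroxymethoxy)-6,7-dimethoxy-2,3-dihydro-4H-chromen-4-one F5 (not isolated), which loses formaldehyde spontaneously at pH 7 to give 10.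

Step 3 (mono-demethylation). The risk is over-cleavage at O6 through the boron chelate, or incomplete conversion. The fallback sets out from 4 and comes back at 5, and replaces selective mono-cleavage by exhaustive cleavage and selective re-methylation. AlBr3 in MeCN (0 °C → rt) removes both the 5- and 6-methyl groups to give 5,6-dihydroxy-7-methoxy-4H-chromen-4-one F6. MeI (1.05 equiv), K2CO3, acetone, rt then methylates only the non-chelated 6-OH; the hydrogen-bonded 5-OH is inert under these conditions.

**Further compounds**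
F1 | step 5 | 2-(3,4-dimethoxyphenyl)-6,7-dimethoxy-4-oxo-4H-chromen-5-yl acetate | COc1ccc(-c2cc(=O)c3c(cc(OC)c(OC)c3OC(C)=O)o2)cc1OC
F2 | step 5 | (2S,4S)-2-(3,4-dimethoxyphenyl)-4-hydroxy-6,7-dimethoxy-3,4-dihydro-2H-chromen-5-yl acetate | COc1ccc([C@@H]2C[C@H](O)c3c(cc(OC)c(OC)c3OC(C)=O)O2)cc1OC
F3 | step 6 | [(6,7-dimethoxy-4-oxo-4H-chromen-5-yl)oxy]methyl 2,2-dimethylpropanoate | COc1cc2occc(=O)c2c(OCOC(=O)C(C)(C)C)c1OC
F4 | step 6 | {[(2S)-2-(3,4-dimethoxyphenyl)-6,7-dimethoxy-4-oxo-3,4-dihydro-2H-chromen-5-yl]oxy}methyl 2,2-dimethylpropanoate | COc1ccc([C@@H]2CC(=O)c3c(cc(OC)c(OC)c3OCOC(=O)C(C)(C)C)O2)cc1OC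
F5 | step 6 | (2S)-2-(3,4-dimethoxyphenyl)-5-(hydroxymethoxy)-6,7-dimethoxy-2,3-dihydro-4H-chromen-4-one | COc1ccc([C@@H]2CC(=O)c3c(cc(OC)c(OC)c3OCO)O2)cc1OC
F6 | step 3 | 5,6-dihydroxy-7-methoxy-4H-chromen-4-one | COc1cc2occc(=O)c2c(O)c1O
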